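1. I count amounts as fractions of the Ja charged: a for Ja, c for Jc, d for Jd, summing to one. Jb is returned by its step, and I count it apart.

| setting | south-east | north-east | amber | teal | grey |
|---|---|---|---|---|---|
| Ja | 0.30 M | 1.6 M | 0.25 M | 0.50 M | 1.0 M |
| Jb | 0.41 mM | 0.41 mM | 0.41 mM | 0.41 mM | 0.41 mM |
| remark | run made earlier | run made earlier |  |  |  |
| time |  |  | 2.0 h | 2.0 h | 2.0 h |

| run | time / min | Jd / % |
|---|---|---|
| south-east | 3.00 | 0.3 |
| south-east | 10.0 | 1.7 |
| south-east | 15.0 | 4.3 |
| south-east | 25.0 | 9.8 |
| south-east | 40.0 | 23.7 |
| south-east | 50.0 | 30.6 |
| south-east | 60.0 | 38.3 |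
| north-east | 5.00 | 0.4 |
| north-east | 8.00 | 1.5 |
| north-east | 12.0 | 3.0 |
| north-east | 15.0 | 4.8 |
| north-east | 25.0 | 11.2 |
| north-east | 40.0 | 22.5 |
| north-east | 60.0 | 38.7 |

(standard deviation of a reading: 0.5 percentage points)

- amount of Jd at the end, in percent of the Ja charged for amber, teal, grey, in this order
- the shape of the row from first to last (hardly changes / falls, then rises / rises all the way / falls all the way / rises, then falls)

- steps under discussion: Jb + Jc -> Jb + Jd; Ja -> Jc
- "hardly changes" means that all values lie within two and a half points (for a concentration: within two and a half percent of the largest)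

2. First instants: c starts at zero, so Ja → Jc is the step that can run, and Jd has to wait for a stock of Jc. The runs show this lag: at 3.00 min the south-east run holds 0.3% Jd, and at 15.0 min it holds 4.3%, beside 4.8% in the north-east run.

3. Integrating Ja → Jc as written, with k its rate constant, gives a = e^(−kt), and the charge has dropped out of this. The step Jb + Jc → Jb + Jd has a rate proportional to Jc while Jb stands constant, which makes it pseudo-first-order, so c and d are free of the charge in the same way.

4. The quantity I carry is the charge exponent, the slope of ln d against ln(charge of Ja) at a fixed time and a fixed charge of Jb. These steps make it zero, and the readings can test that.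

5. Middle: at 40.0 min the south-east run reads 23.7% and the north-east run 22.5%. Jc is feeding Jd by now, and what matters next is how the two steps share the remaining time.

6. Latest readings: at 60.0 min they are 38.3% and 38.7%, which differ by 0.4 percentage points, less than the scatter of 0.5 points. Across charges of 0.30 M and 1.6 M, the charge exponent reads 0.00621.

7. The forecast gives 75%, 75%, 75%, and the shape hardly changes: “Because the kinetics are first order, all three concentrations should give the same percentage”. My exponent gives no level, so I take the forecast's. Supposing that the exponent read at 60.0 min also holds at 2.0 h, it moves amber to grey by 0.65 points at that level, so I also expect hardly changes.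

8. The flasks give 73.8%, 73.8%, 73.8%: hardly changes. From amber to grey the exponent is 0, and in teal the local order is 0, against my reading of 0.00621.

    Jb + Jc → Jb + Jd (k = 2600 /M/h)
    Ja → Jc (k = 1.70 /h)

In amber, Ja has a half-life of 0.41 h by its own step, and Jc has a longer one of 0.65 h, with Jb still at 100% of the catalyst charged at 0.600 h. At 2.00 h Jc is made at 0.233 of the rate at which it is used, and amber holds Ja 3.34%, Jc 22.9% and Jd 73.8%.

All runs are simulated on assumed constants.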